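The ochre and amber runs differ in charge, and comparing them gives the rule for the new flasks.

| flask | electrophile | nucleophile | free base | remark | time |
|---|---|---|---|---|---|
| ochre | 0.0034 M (fed, over 2.5 s) | 0.80 equiv | 3 equiv | run made earlier; the fed solution adds 0.25 times the starting volume |  |
| amber | 0.0025 M (fed, over 2.5 s) | 0.80 equiv | 3 equiv | run made earlier; the fed solution adds 0.25 times the starting volume |  |
| north | 0.0050 M (fed, over 2.5 s) | 0.800 equiv | 6.80 equiv | the fed solution adds 0.25 times the starting volume | 3.0 min |
| west | 0.0050 M (fed, over 2.5 s) | 0.800 equiv | 4.50 equiv | the fed solution adds 0.25 times the starting volume | 3.0 min |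
| south | 0.0050 M (fed, over 2.5 s) | 0.800 equiv | 3.00 equiv | the fed solution adds 0.25 times the starting volume | 3.0 min |

- ochre (time / s: electrophile / %, target / %): 10.0: 80.9, 12.5; 15.0: 74.8, 14.8; 25.0: 65.0, 15.2; 40.0: 58.2, 11.5
- amber (time / s: electrophile / %, target / %): 10.0: 85.8, 11.2; 15.0: 79.3, 14.5; 20.0: 73.9, 14.1; 30.0: 66.5, 12.4; 40.0: 63.9, 14.2

(each reading ± 1 percentage point)

1. part of the electrophile that has reacted at the end, north
2. part of the electrophile that has reacted at the end, west
3. part of the electrophile that has reacted at the end, south
4. what raising the equivalents of free base from its lowest to its highest value here does to the part of the electrophile that has reacted (changes below 5 percentage points count as none) (it falls / no change / it rises)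

- charges are per starting volume, the dose included; the dosed solution carries all of it
- the earlier runs were read with a standard deviation of 1 percentage point

1. **Feed.** In the ochre run the electrophile's half-life over the first reading is about 32.7 s. The feed of 2.5 s is far shorter, so the dose counts as charged at once.

2. **Early end.** Call charge times time the exposure. The ochre run at 15.0 s and the amber run at 20.0 s have nearly equal exposure, and they hold 74.8% and 73.9% of the electrophile, which lie within the scatter. With equivalents held, exposure is therefore taken as the clock.

3. **Late end.** Between the last two ochre readings the half-life reads 94.1 s, longer than at the start, so a single exponential does not fit these readings.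

4. **Join.** From first to last reading, ochre exposure grows by a factor 4.00, which is two doublings. Over these readings each doubling multiplies the remaining electrophile, on average, by 0.848, the doubling factor. The amber run reads 0.863.

5. **Asked time.** South lies 2.73 doublings beyond the last ochre reading, so this reckoning gives 62.9% reacted. The factor was read with free base at 3 equiv in both runs and has no term for it, so carrying the same figure to north and west, and with it no trend, is an assumption.

The forecast gives 68%, 67% and 65% for north, west and south, and no change, saying “so I expect little effect, perhaps a slight rise”.

The flask gives 66.7%, 65.3% and 64.3%, and no change, with a change of 2.4 points.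

    electrophile + nucleophile ⇌ acid set free + target (K = 28.0, k = 16.0 M⁻¹ s⁻¹)
    electrophile + target → side product (k = 18.0 M⁻¹ s⁻¹)
    acid set free + free base ⇌ salt of the base (K = 120 M⁻¹, k = 360 M⁻¹ s⁻¹)
    2 nucleophile → homo dimer (k = 13.0 M⁻¹ s⁻¹)
    nucleophile + acid set free ⇌ protonated nucleophile, settled at all times (K = 1.40 × 10⁵ M⁻¹)

Against the 62.9% reckoned with 0.848, south reacts 64.3%. In north, the step to target has 70% of its turnover behind it at 0.300 min, and the step to homo dimer 96%; the nucleophile, the limiting reagent, ends with 1.22% of its charge still free. The step of electrophile with target has 87% of its turnover behind it at 1.50 min, and north ends with target at 1.19% and side product, counted by the electrophile it holds, at 65.5%.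

North with 27.0 equiv of free base has the same exposure, so 0.848 again gives 62.9%. That flask reacts 72.8%, which is 8.5 points above south and beyond the margin, so free base raised from 3.00 equiv to 27.0 equiv counts as a rise.

The numbers in the tables stem from a simulated flask from invented constants; the scatter is artificial.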